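The route rests on an intramolecular Diels–Alder reaction of an acyclic chain in which the terminal π-bond (C5=C6) of a 1,1-disubstituted allene is the dienophile and a 2-silyloxy diene (C7=C8–C9=C10) is the diene. The step exploits the tetrasubstituted C4=C5 alkene of ring A, exocyclic to ring B, as the allene π-bond that is left over, and the C8 oxygen of ring B as the enol ether. One operation closes both rings, forms C5–C10 and C6–C7 and sets the quaternary centre C10 from the C3 propanoate stereocentre, the only one made by catalysis. The precursor is a (3S)-allenyl propanoate tethered through C1–C2 to an E,Z-silyloxy triene that already carries the acrylate.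

Key step: step 8

Remark: eudesmane numbering is used for all compounds (ring A = C1–C5 and C10; ring B = C5–C10; C11–C13 = acrylate carbons with C12 the ester carbon; C14 = methyl on C10; C15 = methyl on C4); β is the face of the C10 methyl.

Step 1
Reactants: 1 geranyl acetate
Product: 3 (2E)-3-methyl-6-oxohex-2-en-1-yl acetate, via secondary ozonide 2 (not isolated)
Conditions: O3 (1.0 equiv), CH2Cl2, −78 °C; then Me2S, −78 °C → rt
Reagents that add atoms: ozone, [O-][O+]=O
Why: Criegee ozonolysis should be selective for the electron-rich 6,7-alkene over the 2,3-alkene deactivated by the allylic acetate, and reductive work-up gives the aldehyde (future C3) with the E-alkene (future C9=C10) untouched.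

Step 2
Reactants: 3 (2E)-3-methyl-6-oxohex-2-en-1-yl acetate; 4 1-bromobut-2-yne
Product: 6 (2E,6S)-3,7-dimethylnona-2,7,8-triene-1,6-diol, via trimethylsilyl ether acetate 5 (not isolated)
Conditions: CrCl3 (5 mol %), chiral tethered bis(8-quinolinol) ligand (6 mol %, enantiomer giving Re-face addition), Mn powder, Me3SiCl, THF, rt; then K2CO3 (cat.), MeOH, rt
Reagents that add atoms: Me3SiCl, C[Si](C)(C)Cl (silyl group of 5 only)
Why: In this catalytic asymmetric Nozaki–Hiyama–Kishi reaction the but-2-ynylchromium species should add by SE2' to give the α-allenyl carbinol, the ligand setting C3 as S by reagent control, and methanolysis then removes the silyl ether and the acetate.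

Step 3
Reactants: 6 (2E,6S)-3,7-dimethylnona-2,7,8-triene-1,6-diol
Product: 7 (2E,6S)-6-hydroxy-3,7-dimethylnona-2,7,8-trienal
Conditions: TEMPO (10 mol %), PhI(OAc)2, CH2Cl2, rt
Reagents that add atoms: none
Why: TEMPO-catalysed oxoammonium oxidation should take the primary allylic alcohol in preference to the hindered secondary allenyl carbinol and should not isomerise the E-enal.

Step 4
Reactants: 7 (2E,6S)-6-hydroxy-3,7-dimethylnona-2,7,8-trienal
Product: 8 (4S,7E)-3,7-dimethyl-9-oxonona-1,2,7-trien-4-yl propanoate
Conditions: (EtCO)2O, Et3N, DMAP (cat.), CH2Cl2, 0 °C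
Reagents that add atoms: propanoic anhydride, CCC(=O)OC(=O)CC
Why: DMAP-catalysed acylation installs the C3 propanoate of the target with retention at the stereocentre.

Step 5
Reactants: 8 (4S,7E)-3,7-dimethyl-9-oxonona-1,2,7-trien-4-yl propanoate; 9 methyl 2-(bromomethyl)acrylate
Product: 10 methyl (5E,9S)-4-hydroxy-6,10-dimethyl-2-methylidene-9-(propanoyloxy)dodeca-5,10,11-trienoate (both C4 epimers)
Conditions: Zn dust, THF/saturated aqueous NH4Cl, 0 °C → rt
Reagents that add atoms: none
Why: In this Barbier allylation the 2-(methoxycarbonyl)allylzinc reagent should add 1,2 to the enal, forming C7–C8 and delivering the intact acrylate; the new carbinol centre is oxidised away in step 6.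

Step 6
Reactants: 10 methyl (5E,9S)-4-hydroxy-6,10-dimethyl-2-methylidene-9-(propanoyloxy)dodeca-5,10,11-trienoate
Product: 11 methyl (5E,9S)-6,10-dimethyl-2-methylidene-4-oxo-9-(propanoyloxy)dodeca-5,10,11-trienoate
Conditions: Dess–Martin periodinane, pyridine, CH2Cl2, 0 °C
Reagents that add atoms: none
Why: Dess–Martin oxidation under buffered, non-basic conditions should give the enone without moving the acrylate double bond into conjugation with the new ketone.

Step 7
Reactants: 11 methyl (5E,9S)-6,10-dimethyl-2-methylidene-4-oxo-9-(propanoyloxy)dodeca-5,10,11-trienoate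
Product: 12 methyl (3Z,5E,9S)-4-(tert-butyldimethylsilyloxy)-6,10-dimethyl-2-methylidene-9-(propanoyloxy)dodeca-3,5,10,11-tetraenoate
Conditions: TBSOTf, Et3N, CH2Cl2, −78 °C (base added last)
Reagents that add atoms: tert-butyldimethylsilyl trifluoromethanesulfonate, CC(C)(C)[Si](C)(C)OS(=O)(=O)C(F)(F)F
Why: Soft enolisation removes the most acidic proton (C7, α to the ketone and allylic to the acrylate) and should give the cross-conjugated 2-silyloxy diene as the Z enol ether, with the acrylate cis to oxygen and so on the outside of the diene.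

Step 8
Reactants: 12 methyl (3Z,5E,9S)-4-(tert-butyldimethylsilyloxy)-6,10-dimethyl-2-methylidene-9-(propanoyloxy)dodeca-3,5,10,11-tetraenoate
Product: 13 methyl (3S,7S,10R)-8-(tert-butyldimethylsilyloxy)-3-(propanoyloxy)eudesma-4,8,11(13)-trien-12-oate (10β-methyl, 3β-propanoyloxy, 7α-side chain)
Conditions: PhMe (0.005 M), BHT (10 mol %), base-washed sealed tube, 160 °C
Reagents that add atoms: none
Why: A thermal, concerted but asynchronous [4+2] cycloaddition (intramolecular Diels–Alder reaction) adds the diene C7=C8–C9=C10 across the terminal allene π-bond C5=C6; the closest known reaction type is the intramolecular Diels–Alder reaction of allenes that react through their distal double bond and keep the proximal one as a ring alkene. Ring B closes as the cycloadduct itself (bonds C5–C10 and C6–C7, six-membered transition state), and ring A closes in the same event through the tether C1–C3, the untouched allene π-bond becoming the endocyclic C4=C5 bond. At C10 the tether must sit outside on the E-configured C9=C10 bond with the methyl inside, and the face is chosen by C3: allylic 1,2-strain with the C4 methyl should turn the propanoyloxy group pseudoaxial on the sofa-shaped nascent ring A, where it avoids C9–H and the body of the diene and lies on the side of the inside methyl, so that O3 and C14 end cis (10R from 3S). C7 is fixed stereospecifically by the Z enol ether (acrylate outside, hence trans to the C10 methyl) and is corrected in step 10. The step needs distal rather than proximal allene selectivity, which is secured because the proximal mode would join the two fully substituted carbons C4 and C10 in a five-membered ring, and it must outrun a [1,5]-hydrogen shift of the diene, hence dilution and the lowest workable temperature; since C3 is fixed, any C10 epimer is a separable diastereomer.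

Step 9
Reactants: 13 methyl (3S,7S,10R)-8-(tert-butyldimethylsilyloxy)-3-(propanoyloxy)eudesma-4,8,11(13)-trien-12-oate
Product: 14 methyl (3S,7S,10R)-8-oxo-3-(propanoyloxy)eudesma-4,11(13)-dien-12-oate (7α-side chain)
Conditions: HF·pyridine, pyridine, THF, 0 °C
Reagents that add atoms: none
Why: Buffered protodesilylation of the silyl enol ether should give the C8 ketone without touching the epimerisable C7 centre, the esters or the skipped acrylate.

Step 10
Reactants: 14 methyl (3S,7S,10R)-8-oxo-3-(propanoyloxy)eudesma-4,11(13)-dien-12-oate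
Product: 16 methyl (3S,7R,10R)-8-oxo-3-(propanoyloxy)eudesma-4,11(13)-dien-12-oate (7β-side chain), via potassium dienolate 15 (not isolated)
Conditions: KN(SiMe3)2 (0.98 equiv), THF, −78 → −30 °C; then AcOH, THF, −78 °C
Reagents that add atoms: KN(SiMe3)2, C[Si](C)(C)[N-][Si](C)(C)C.[K+] (potassium of 15 only)
Why: Equilibrating deprotonation should give the conjugated C7=C8 dienolate, and kinetic α-protonation at C7 should then come axially from the face opposite the axial C10 methyl (ring B is a locked chair because C1 must stay near the C4=C5 plane), placing the acrylate equatorial and cis to that methyl (7R).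

Step 11
Reactants: 16 methyl (3S,7R,10R)-8-oxo-3-(propanoyloxy)eudesma-4,11(13)-dien-12-oate
Product: 17 methyl (3S,7R,8R,10R)-8-hydroxy-3-(propanoyloxy)eudesma-4,11(13)-dien-12-oate
Conditions: NaBH4, CeCl3·7H2O, MeOH, −78 °C
Reagents that add atoms: none
Why: Luche reduction is chemoselective for the ketone over the acrylate and the esters, and since axial hydride delivery is blocked by the syn-axial C10 methyl, hydride should add equatorially from the opposite face to give the axial 8β-alcohol, cis to the acrylate (8R).

Step 12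
Reactants: 17 methyl (3S,7R,8R,10R)-8-hydroxy-3-(propanoyloxy)eudesma-4,11(13)-dien-12-oate
Product: 18 methyl (3S,7R,8R,10R)-8-acetoxy-3-(propanoyloxy)eudesma-4,11(13)-dien-12-oate
Conditions: Ac2O, pyridine, DMAP (cat.), CH2Cl2, 0 °C → rt
Reagents that add atoms: acetic anhydride, CC(=O)OC(C)=O
Why: DMAP-catalysed acetylation of the axial secondary alcohol, run directly on the crude alcohol to forestall lactonisation onto the acrylate ester, should give the target.

Compound list
1 | geranyl acetate, (2E)-3,7-dimethylocta-2,6-dien-1-yl acetate | CC(C)=CCC/C(C)=C/COC(C)=O | starting material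
2 | secondary ozonide, (2E)-5-(5,5-dimethyl-1,2,4-trioxolan-3-yl)-3-methylpent-2-en-1-yl acetate | CC(=O)OC/C=C(\C)CCC1OOC(C)(C)O1 | intermediate (not isolated)
3 | (2E)-3-methyl-6-oxohex-2-en-1-yl acetate | O=CCC/C(C)=C/COC(C)=O | intermediate
4 | 1-bromobut-2-yne | CC#CCBr | starting material
5 | (2E,6S)-3,7-dimethyl-6-(trimethylsilyloxy)nona-2,7,8-trien-1-yl acetate | C=C=C(C)[C@@H](O[Si](C)(C)C)CC/C(C)=C/COC(C)=O | intermediate (not isolated)
6 | (2E,6S)-3,7-dimethylnona-2,7,8-triene-1,6-diol | C=C=C(C)[C@@H](O)CC/C(C)=C/CO | intermediate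
7 | (2E,6S)-6-hydroxy-3,7-dimethylnona-2,7,8-trienal | C=C=C(C)[C@@H](O)CC/C(C)=C/C=O | intermediate
8 | (4S,7E)-3,7-dimethyl-9-oxonona-1,2,7-trien-4-yl propanoate | C=C=C(C)[C@@H](OC(=O)CC)CC/C(C)=C/C=O | intermediate
9 | methyl 2-(bromomethyl)acrylate | C=C(CBr)C(=O)OC | starting material
10 | methyl (5E,9S)-4-hydroxy-6,10-dimethyl-2-methylidene-9-(propanoyloxy)dodeca-5,10,11-trienoate (both C4 epimers) | C=C=C(C)[C@@H](OC(=O)CC)CC/C(C)=C/C(O)CC(=C)C(=O)OC | intermediate
11 | methyl (5E,9S)-6,10-dimethyl-2-methylidene-4-oxo-9-(propanoyloxy)dodeca-5,10,11-trienoate | C=C=C(C)[C@@H](OC(=O)CC)CC/C(C)=C/C(=O)CC(=C)C(=O)OC | intermediate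
12 | methyl (3Z,5E,9S)-4-(tert-butyldimethylsilyloxy)-6,10-dimethyl-2-methylidene-9-(propanoyloxy)dodeca-3,5,10,11-tetraenoate | C=C=C(C)[C@@H](OC(=O)CC)CC/C(C)=C/C(O[Si](C)(C)C(C)(C)C)=C/C(=C)C(=O)OC | intermediate
13 | methyl (3S,7S,10R)-8-(tert-butyldimethylsilyloxy)-3-(propanoyloxy)eudesma-4,8,11(13)-trien-12-oate | C=C(C(=O)OC)[C@@H]1CC2=C(C)[C@@H](OC(=O)CC)CC[C@]2(C)C=C1O[Si](C)(C)C(C)(C)C | intermediate
14 | methyl (3S,7S,10R)-8-oxo-3-(propanoyloxy)eudesma-4,11(13)-dien-12-oate | C=C(C(=O)OC)[C@@H]1CC2=C(C)[C@@H](OC(=O)CC)CC[C@]2(C)CC1=O | intermediate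
15 | potassium (3S,10R)-12-methoxy-12-oxo-3-(propanoyloxy)eudesma-4,7,11(13)-trien-8-olate | C=C(C(=O)OC)C=1CC2=C(C)[C@@H](OC(=O)CC)CC[C@]2(C)CC=1[O-].[K+] | intermediate (not isolated)
16 | methyl (3S,7R,10R)-8-oxo-3-(propanoyloxy)eudesma-4,11(13)-dien-12-oate | C=C(C(=O)OC)[C@H]1CC2=C(C)[C@@H](OC(=O)CC)CC[C@]2(C)CC1=O | intermediate
17 | methyl (3S,7R,8R,10R)-8-hydroxy-3-(propanoyloxy)eudesma-4,11(13)-dien-12-oate | C=C(C(=O)OC)[C@H]1CC2=C(C)[C@@H](OC(=O)CC)CC[C@]2(C)C[C@H]1O | intermediate
18 | methyl (3S,7R,8R,10R)-8-acetoxy-3-(propanoyloxy)eudesma-4,11(13)-dien-12-oate | C=C(C(=O)OC)[C@H]1CC2=C(C)[C@@H](OC(=O)CC)CC[C@]2(C)C[C@H]1OC(C)=O | target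

Total step count: 12. Longest linear sequence: 12 steps (from geranyl acetate 1).

Steps most likely to fail

Step 8. The cycloaddition may take the wrong diene face, so that the C3 oxygen ends trans to the C10 methyl, and it may lose material to a [1,5]-hydrogen shift of the diene. The facial argument from C3 is a model and not a secured preference; a weak preference is handled by separating the C10 epimers, an inverted one by the following fallback, which keeps C3 as relay and inverts it afterwards. It sets out from 3 and returns at 14. Step 2 run with the enantiomeric ligand should give, through (2E,6R)-3,7-dimethyl-6-(trimethylsilyloxy)nona-2,7,8-trien-1-yl acetate F1 (not isolated), (2E,6R)-3,7-dimethylnona-2,7,8-triene-1,6-diol F2. TEMPO/PhI(OAc)2 oxidation should give (2E,6R)-6-hydroxy-3,7-dimethylnona-2,7,8-trienal F3, and TBSCl/imidazole the silyl ether (2E,6R)-6-(tert-butyldimethylsilyloxy)-3,7-dimethylnona-2,7,8-trienal F4. Zinc Barbier addition of 9 should give methyl (5E,9R)-9-(tert-butyldimethylsilyloxy)-4-hydroxy-6,10-dimethyl-2-methylidenedodeca-5,10,11-trienoate F5, and Dess–Martin oxidation the ketone methyl (5E,9R)-9-(tert-butyldimethylsilyloxy)-6,10-dimethyl-2-methylidene-4-oxododeca-5,10,11-trienoate F6. TBSOTf/Et3N should give methyl (3Z,5E,9R)-4,9-bis(tert-butyldimethylsilyloxy)-6,10-dimethyl-2-methylidenedodeca-3,5,10,11-tetraenoate F7, and thermolysis as in step 8 the adduct methyl (3R,7S,10R)-3,8-bis(tert-butyldimethylsilyloxy)eudesma-4,8,11(13)-trien-12-oate F8. HF·pyridine removes both silyl groups to give methyl (3R,7S,10R)-3-hydroxy-8-oxoeudesma-4,11(13)-dien-12-oate F9. A Mitsunobu reaction (EtCO2H, PPh3, DIAD) then inverts C3 and installs the propanoate, giving 14; SN2' attack is disfavoured because C5 is fully substituted.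

Step 10. The dienolate may be protonated at C13, which moves the double bond into conjugation as the C7=C11 alkylidene keto ester, or protonation at C7 may be unselective. The fallback replaces kinetic by thermodynamic control and makes no new compound: it sets out from 14, equilibrates it with DBU (cat.) in CH2Cl2 at rt, and returns at 16. The equatorial 7β epimer should predominate, though modestly because C5 is sp2 and offers no second syn-axial hydrogen; the epimers are separated by chromatography and recovered 14 is resubmitted.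

Step 2. Regioselectivity (allenyl versus homopropargyl transfer) or enantioselectivity may erode in the chromium-catalysed addition to an unbranched aldehyde. The fallback sets the stereocentre by ketone reduction; it sets out from 3 and returns at 6. Indium-mediated Barbier addition of 4 (In, THF/H2O) should give racemic (2E)-6-hydroxy-3,7-dimethylnona-2,7,8-trien-1-yl acetate F10, and Dess–Martin oxidation the allenyl ketone (2E)-3,7-dimethyl-6-oxonona-2,7,8-trien-1-yl acetate F11. Corey–Bakshi–Shibata reduction with the (R)-methyl oxazaborolidine and catecholborane (allenyl as the large group) should give (2E,6S)-6-hydroxy-3,7-dimethylnona-2,7,8-trien-1-yl acetate F12, and K2CO3/MeOH then gives 6.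

Further compounds
F1 | step 8 | (2E,6R)-3,7-dimethyl-6-(trimethylsilyloxy)nona-2,7,8-trien-1-yl acetate (not isolated) | C=C=C(C)[C@H](O[Si](C)(C)C)CC/C(C)=C/COC(C)=O
F2 | step 8 | (2E,6R)-3,7-dimethylnona-2,7,8-triene-1,6-diol | C=C=C(C)[C@H](O)CC/C(C)=C/CO
F3 | step 8 | (2E,6R)-6-hydroxy-3,7-dimethylnona-2,7,8-trienal | C=C=C(C)[C@H](O)CC/C(C)=C/C=O
F4 | step 8 | (2E,6R)-6-(tert-butyldimethylsilyloxy)-3,7-dimethylnona-2,7,8-trienal | C=C=C(C)[C@H](O[Si](C)(C)C(C)(C)C)CC/C(C)=C/C=O
F5 | step 8 | methyl (5E,9R)-9-(tert-butyldimethylsilyloxy)-4-hydroxy-6,10-dimethyl-2-methylidenedodeca-5,10,11-trienoate (both C4 epimers) | C=C=C(C)[C@H](O[Si](C)(C)C(C)(C)C)CC/C(C)=C/C(O)CC(=C)C(=O)OC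
F6 | step 8 | methyl (5E,9R)-9-(tert-butyldimethylsilyloxy)-6,10-dimethyl-2-methylidene-4-oxododeca-5,10,11-trienoate | C=C=C(C)[C@H](O[Si](C)(C)C(C)(C)C)CC/C(C)=C/C(=O)CC(=C)C(=O)OC
F7 | step 8 | methyl (3Z,5E,9R)-4,9-bis(tert-butyldimethylsilyloxy)-6,10-dimethyl-2-methylidenedodeca-3,5,10,11-tetraenoate | C=C=C(C)[C@H](O[Si](C)(C)C(C)(C)C)CC/C(C)=C/C(O[Si](C)(C)C(C)(C)C)=C/C(=C)C(=O)OC
F8 | step 8 | methyl (3R,7S,10R)-3,8-bis(tert-butyldimethylsilyloxy)eudesma-4,8,11(13)-trien-12-oate | C=C(C(=O)OC)[C@@H]1CC2=C(C)[C@H](O[Si](C)(C)C(C)(C)C)CC[C@]2(C)C=C1O[Si](C)(C)C(C)(C)C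
F9 | step 8 | methyl (3R,7S,10R)-3-hydroxy-8-oxoeudesma-4,11(13)-dien-12-oate | C=C(C(=O)OC)[C@@H]1CC2=C(C)[C@H](O)CC[C@]2(C)CC1=O
F0 | step 10 | none | none
F10 | step 2 | racemic (2E)-6-hydroxy-3,7-dimethylnona-2,7,8-trien-1-yl acetate | C=C=C(C)C(O)CC/C(C)=C/COC(C)=O
F11 | step 2 | (2E)-3,7-dimethyl-6-oxonona-2,7,8-trien-1-yl acetate | C=C=C(C)C(=O)CC/C(C)=C/COC(C)=O
F12 | step 2 | (2E,6S)-6-hydroxy-3,7-dimethylnona-2,7,8-trien-1-yl acetate | C=C=C(C)[C@@H](O)CC/C(C)=C/COC(C)=O
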